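**Retrosynthetic overview**

- **Feature:** in the central ring B (C1 OH, C3 CH2CH2 bridge to ring A) the two diarylmethane CH2 carbons on C2 and C4 each lie between two arenes. They stand ortho and para to the C1 oxygen and lead to identical 4-hydroxyphenyl rings C and D.
- **Key disconnection:** both CH2 groups are traced back to C=O and each ketone is cut on both sides. This gives the C2,C4-dibromide, two CO and two 4-(benzyloxy)phenylboronic acids (double carbonylative Suzuki coupling, four C–C bonds, five components).
- **Precursor:** the dibromo bibenzyl is cut at the bridge (Horner–Wadsworth–Emmons olefination, then diimide) into 3-(benzyloxy)-2,6-dibromobenzaldehyde and the ring-A benzylic phosphonate. The second bromine comes from para-bromination of 2-bromo-3-hydroxybenzaldehyde.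
- **End game:** hydride reduction of both ketones, then one hydrogenolysis that removes the two benzhydrylic hydroxyls and the four benzyl ethers.
- **Rings:** no ring is formed at any stage. Rings A, B, C and D are all bought as benzenes and joined in the order A–B (bridge), then C and D together.

Key step: step 9

Remark: the target has no stereocentre, stereogenic axis or configured double bond. It is achiral, so no enantiomer has to be chosen. Ring B is numbered C1 (oxygen), C2, C3 (bridge), C4 throughout.

**Step 1**
Reactants: 1 2-bromo-3-hydroxybenzaldehyde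
Product: 2 2,6-dibromo-3-hydroxybenzaldehyde
Conditions: Br2 (1.0 equiv), AcOH, rt
Reagents that add atoms: bromine, BrBr
Why: Electrophilic aromatic bromination in which the C3 hydroxyl directs, its crowded ortho site C2 is already blocked by bromine, and of the two open sites the para carbon C6 should react ahead of the ortho carbon C4 in a polar protic medium, as in the para-bromination of 3-hydroxybenzaldehyde itself.

**Step 2**
Reactants: 2 2,6-dibromo-3-hydroxybenzaldehyde
Product: 3 3-(benzyloxy)-2,6-dibromobenzaldehyde
Conditions: BnBr, K2CO3, DMF, rt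
Reagents that add atoms: benzyl bromide, BrCc1ccccc1
Why: Williamson ether synthesis on an acidic bromophenol, to which the aldehyde and the aryl bromides are inert.

**Step 3**
Reactants: 4 3-hydroxy-5-methoxybenzaldehyde
Product: 5 3-(benzyloxy)-5-methoxybenzaldehyde
Conditions: BnBr, K2CO3, DMF, rt
Reagents that add atoms: benzyl bromide, BrCc1ccccc1
Why: Williamson ether synthesis that masks the only phenol of ring A with the same group that is used on the other rings, so that one final step frees all four.

**Step 4**
Reactants: 5 3-(benzyloxy)-5-methoxybenzaldehyde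
Product: 6 [3-(benzyloxy)-5-methoxyphenyl]methanol
Conditions: NaBH4, MeOH, 0 °C
Reagents that add atoms: none
Why: Borohydride reduction of an aromatic aldehyde, which leaves both aryl ethers untouched.

**Step 5**
Reactants: 6 [3-(benzyloxy)-5-methoxyphenyl]methanol
Product: 7 1-(benzyloxy)-3-(bromomethyl)-5-methoxybenzene
Conditions: PBr3, CH2Cl2, 0 °C
Reagents that add atoms: phosphorus tribromide, BrP(Br)Br
Why: Bromide displaces the phosphite ester of a primary benzylic alcohol (SN2), and the two meta alkoxy groups do not stabilise a benzylic cation, so the bromide should be stable enough to handle.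

**Step 6**
Reactants: 7 1-(benzyloxy)-3-(bromomethyl)-5-methoxybenzene
Product: 8 diethyl {[3-(benzyloxy)-5-methoxyphenyl]methyl}phosphonate
Conditions: P(OEt)3 (neat), 130 °C
Reagents that add atoms: triethyl phosphite, CCOP(OCC)OCC
Why: Michaelis–Arbuzov reaction of a primary benzylic bromide, driven by loss of volatile bromoethane.

**Step 7**
Reactants: 8 diethyl {[3-(benzyloxy)-5-methoxyphenyl]methyl}phosphonate; 3 3-(benzyloxy)-2,6-dibromobenzaldehyde
Product: 10 (E)-1-(benzyloxy)-2,4-dibromo-3-{2-[3-(benzyloxy)-5-methoxyphenyl]ethenyl}benzene, via potassium salt of the benzylic carbanion of phosphonate 8 9 (not isolated)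
Conditions: KOt-Bu (1.0 equiv), THF, 0 °C; then 3, 0 °C to rt
Reagents that add atoms: none
Why: Horner–Wadsworth–Emmons olefination of a non-enolisable aldehyde, in which pre-forming the anion leaves no free alkoxide to attack the activated ortho bromides, and the expected E geometry is of no consequence because the alkene is saturated next.

**Step 8**
Reactants: 10 (E)-1-(benzyloxy)-2,4-dibromo-3-{2-[3-(benzyloxy)-5-methoxyphenyl]ethenyl}benzene
Product: 11 1-(benzyloxy)-2,4-dibromo-3-{2-[3-(benzyloxy)-5-methoxyphenyl]ethyl}benzene
Conditions: TsNHNH2 (excess, in portions), NaOAc, DME–H2O, reflux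
Reagents that add atoms: none
Why: Diimide reduction transfers two hydrogens to the C=C bond in a concerted way and touches neither the C–Br bonds nor the O-benzyl bonds, both of which catalytic hydrogenation would endanger.

**Step 9**
Reactants: 11 1-(benzyloxy)-2,4-dibromo-3-{2-[3-(benzyloxy)-5-methoxyphenyl]ethyl}benzene; 12 4-(benzyloxy)phenylboronic acid (two equivalents consumed); 13 carbon monoxide (two equivalents consumed)
Product: 15 [4-(benzyloxy)-2-{2-[3-(benzyloxy)-5-methoxyphenyl]ethyl}-1,3-phenylene]bis{[4-(benzyloxy)phenyl]methanone}, via {4-(benzyloxy)-2-{2-[3-(benzyloxy)-5-methoxyphenyl]ethyl}-3-bromophenyl}[4-(benzyloxy)phenyl]methanone 14 (not isolated)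
Conditions: Pd(OAc)2 (10 mol %), di(1-adamantyl)-n-butylphosphine (30 mol %), K2CO3 (6 equiv), CO (5 bar), anisole, 100 °C; 12 (3 equiv) in 1,4-dioxane dosed by pump over 6 h
Reagents that add atoms: carbon monoxide 13, [C-]#[O+]; 4-(benzyloxy)phenylboronic acid 12, OB(O)c1ccc(OCc2ccccc2)cc1
Why: This is a carbonylative Suzuki–Miyaura coupling run twice on one ring: Pd(0) adds oxidatively into a C–Br bond, CO inserts to give an acylpalladium bromide, the boronate formed from 12 and carbonate transmetallates, and reductive elimination releases the diaryl ketone, so that each cycle makes the ring–carbonyl and the carbonyl–aryl bond and two cycles make four bonds from five components. The closest known reaction type is the palladium-catalysed carbonylative coupling of ortho-substituted and ortho,ortho'-disubstituted aryl halides with arylboronic acids to hindered benzophenones, and twofold versions on dihaloarenes are also known. The mono-ortho-substituted C4–Br should react first to give 14, and the new acyl group then makes the ring somewhat less electron-rich, which helps oxidative addition at the C2–Br flanked by OBn and the bridge. The selectivity needed is CO insertion before transmetallation and before C–H arylation of ring A to a 9,10-dihydrophenanthrene: crowding at both arylpalladium centres slows transmetallation and speeds migratory insertion, which moves the metal one atom away from the ring, and CO pressure, the bulky electron-rich phosphine and a low stationary concentration of 12 push the same way. No ring closes and no stereocentre forms, and the benzyl and methyl ethers are inert to these conditions.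

**Step 10**
Reactants: 15 [4-(benzyloxy)-2-{2-[3-(benzyloxy)-5-methoxyphenyl]ethyl}-1,3-phenylene]bis{[4-(benzyloxy)phenyl]methanone}
Product: 16 [4-(benzyloxy)-2-{2-[3-(benzyloxy)-5-methoxyphenyl]ethyl}-1,3-phenylene]bis{[4-(benzyloxy)phenyl]methanol} (mixture of diastereomers, racemic)
Conditions: LiAlH4, THF, 0 °C to reflux; aqueous NaOH work-up
Reagents that add atoms: none
Why: Hydride reduction with a small, strong donor that should also reach the C2 carbonyl twisted between OBn and the bridge; the two new carbinol stereocentres are set without control and are both erased in step 11, so the mixture is carried on as such.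

**Step 11**
Reactants: 16 [4-(benzyloxy)-2-{2-[3-(benzyloxy)-5-methoxyphenyl]ethyl}-1,3-phenylene]bis{[4-(benzyloxy)phenyl]methanol}
Product: 17 2,4-bis(4-hydroxybenzyl)-3-[2-(3-hydroxy-5-methoxyphenyl)ethyl]phenol (target)
Conditions: H2 (3 bar), 10 % Pd/C, EtOAc–EtOH–AcOH, rt
Reagents that add atoms: none
Why: Catalytic hydrogenolysis, in which each carbinol carbon is doubly benzylic and para to an oxygen on its outer ring, so its C–O bond should be cleaved on palladium under weak acid together with the four O-benzyl bonds, while the methyl ether, the bridge and the arenes are inert and the achiral target results.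

**Compound list**

1 | 2-bromo-3-hydroxybenzaldehyde | O=Cc1cccc(O)c1Br | starting material
2 | 2,6-dibromo-3-hydroxybenzaldehyde | O=Cc1c(Br)ccc(O)c1Br | intermediate
3 | 3-(benzyloxy)-2,6-dibromobenzaldehyde | O=Cc1c(Br)ccc(OCc2ccccc2)c1Br | intermediate
4 | 3-hydroxy-5-methoxybenzaldehyde | COc1cc(O)cc(C=O)c1 | starting material
5 | 3-(benzyloxy)-5-methoxybenzaldehyde | COc1cc(OCc2ccccc2)cc(C=O)c1 | intermediate
6 | [3-(benzyloxy)-5-methoxyphenyl]methanol | COc1cc(OCc2ccccc2)cc(CO)c1 | intermediate
7 | 1-(benzyloxy)-3-(bromomethyl)-5-methoxybenzene | COc1cc(OCc2ccccc2)cc(CBr)c1 | intermediate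
8 | diethyl {[3-(benzyloxy)-5-methoxyphenyl]methyl}phosphonate | CCOP(=O)(Cc1cc(OC)cc(OCc2ccccc2)c1)OCC | intermediate
9 | potassium salt of the benzylic carbanion of phosphonate 8 | CCOP(=O)([CH-]c1cc(OC)cc(OCc2ccccc2)c1)OCC.[K+] | intermediate (not isolated)
10 | (E)-1-(benzyloxy)-2,4-dibromo-3-{2-[3-(benzyloxy)-5-methoxyphenyl]ethenyl}benzene | COc1cc(OCc2ccccc2)cc(/C=C/c2c(Br)ccc(OCc3ccccc3)c2Br)c1 | intermediate
11 | 1-(benzyloxy)-2,4-dibromo-3-{2-[3-(benzyloxy)-5-methoxyphenyl]ethyl}benzene | COc1cc(OCc2ccccc2)cc(CCc2c(Br)ccc(OCc3ccccc3)c2Br)c1 | intermediate (key-step precursor)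
12 | 4-(benzyloxy)phenylboronic acid | OB(O)c1ccc(OCc2ccccc2)cc1 | starting material
13 | carbon monoxide | [C-]#[O+] | starting material
14 | {4-(benzyloxy)-2-{2-[3-(benzyloxy)-5-methoxyphenyl]ethyl}-3-bromophenyl}[4-(benzyloxy)phenyl]methanone | COc1cc(OCc2ccccc2)cc(CCc2c(C(=O)c3ccc(OCc4ccccc4)cc3)ccc(OCc3ccccc3)c2Br)c1 | intermediate (not isolated)
15 | [4-(benzyloxy)-2-{2-[3-(benzyloxy)-5-methoxyphenyl]ethyl}-1,3-phenylene]bis{[4-(benzyloxy)phenyl]methanone} | COc1cc(OCc2ccccc2)cc(CCc2c(C(=O)c3ccc(OCc4ccccc4)cc3)ccc(OCc3ccccc3)c2C(=O)c2ccc(OCc3ccccc3)cc2)c1 | intermediate (key-step product)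
16 | [4-(benzyloxy)-2-{2-[3-(benzyloxy)-5-methoxyphenyl]ethyl}-1,3-phenylene]bis{[4-(benzyloxy)phenyl]methanol}, mixture of diastereomers | COc1cc(OCc2ccccc2)cc(CCc2c(C(O)c3ccc(OCc4ccccc4)cc3)ccc(OCc3ccccc3)c2C(O)c2ccc(OCc3ccccc3)cc2)c1 | intermediate
17 | 2,4-bis(4-hydroxybenzyl)-3-[2-(3-hydroxy-5-methoxyphenyl)ethyl]phenol | COc1cc(O)cc(CCc2c(Cc3ccc(O)cc3)ccc(O)c2Cc2ccc(O)cc2)c1 | target
18 | 4-(benzyloxy)benzaldehyde | O=Cc1ccc(OCc2ccccc2)cc1 | starting material (fallback to step 9 only)
19 | 2,4-dibromophenol | Oc1ccc(Br)cc1Br | starting material (fallback to step 1 only)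

**Step count**

- Total step count: 11.
- Longest linear sequence: 9 steps (from 4 through steps 3–11). The ring-B branch from 1 runs through 7 steps.

**Steps most likely to fail**

**Step 9.**
- Risk: oxidative addition into the C2–Br bond, flanked by OBn and the bridge, may be too slow at a CO-saturated palladium(0), so that the sequence stops after the first carbonylation. Direct biaryl coupling and C–H arylation of ring A may also drain the arylpalladium species.
- Fallback: it gives up palladium and carbon monoxide and takes the one-carbon links from an aldehyde. It sets out from 11.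
- Route: double bromine–lithium exchange (t-BuLi, 4.2 equiv, THF–Et2O, −78 °C) should give the 2,4-dilithiated bibenzyl F1. Addition of 4-(benzyloxy)benzaldehyde 18 (2.5 equiv) and aqueous quench should give the bis-carbinol directly. The fallback comes back to the route at 16 and replaces steps 9 and 10.

**Step 11.**
- Risk: the acid may ionise the doubly aryl-stabilised carbinols faster than the catalyst cleaves them. A nucleophilic carbon of ring A (ortho or para to each of its two oxygens) may then capture the cation in a seven-membered Friedel–Crafts closure. Hydrogenolysis may also stall at the shielded C2 carbinol.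
- Fallback: it turns the hydroxyls into better leaving groups for the metal and removes the acid. It sets out from 16.
- Route: acetylation (Ac2O, DMAP, pyridine, rt) should give the bis-benzhydryl diacetate F2. This is hydrogenolysed under neutral conditions (H2, Pd(OH)2/C, EtOAc–EtOH, rt) with loss of both acetates and all four benzyl groups. The fallback comes back to the route at 17.

**Step 1.**
- Risk: attack at C4 (ortho to the hydroxyl) may compete with attack at C6, and a third bromination may follow. The products would be regioisomers that are hard to separate.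
- Fallback: it buys both bromines in place and introduces the formyl carbon last. It sets out from 2,4-dibromophenol 19, which takes the place of 1.
- Route: O-benzylation (BnBr, K2CO3, DMF) should give 1-(benzyloxy)-2,4-dibromobenzene F3. LDA (THF, −78 °C) should remove the most acidic ring proton, the one between the two bromines, to give [3-(benzyloxy)-2,6-dibromophenyl]lithium F4. A DMF quench at −78 °C should give the aldehyde. The fallback comes back to the route at 3 and replaces steps 1 and 2.

**Further compounds**

F1 | step 9 | 1-(benzyloxy)-2,4-dilithio-3-{2-[3-(benzyloxy)-5-methoxyphenyl]ethyl}benzene | COc1cc(OCc2ccccc2)cc(CCc2c([Li])ccc(OCc3ccccc3)c2[Li])c1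
F2 | step 11 | [4-(benzyloxy)-2-{2-[3-(benzyloxy)-5-methoxyphenyl]ethyl}-1,3-phenylene]bis{[4-(benzyloxy)phenyl]methylene} diacetate, mixture of diastereomers | COc1cc(OCc2ccccc2)cc(CCc2c(C(OC(C)=O)c3ccc(OCc4ccccc4)cc3)ccc(OCc3ccccc3)c2C(OC(C)=O)c2ccc(OCc3ccccc3)cc2)c1
F3 | step 1 | 1-(benzyloxy)-2,4-dibromobenzene | Brc1ccc(OCc2ccccc2)c(Br)c1
F4 | step 1 | [3-(benzyloxy)-2,6-dibromophenyl]lithium | [Li]c1c(Br)ccc(OCc2ccccc2)c1Br
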